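**Plan**

- Retrosynthesis: the C7''–OH bond and then the O4'–C8'' ether bond of the target are cut, giving tricin and p-coumaryl alcohol. Tricin is cut at O1–C2 and C2=C3 (chalcone), and p-coumaryl alcohol is traced back to p-coumaric acid.
- Enabling feature: the side chain is an arylglycerol β-aryl ether. O4' of ring B, flanked by the 3'- and 5'-methoxy groups, is bound to C8'', and the neighbouring C7'' carbinol sits para to the free 4''-OH of the p-hydroxyphenyl ring. This is the pattern left by phenoxyl radical combination at O4'/C8'' followed by hydration of a p-quinone methide at C7''.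
- Forward: rings A and B come from the two aromatic starting materials. The C2=C3 bond is made by aldol condensation, ring C is closed by oxidative cyclisation, and debenzylation gives tricin. p-Coumaryl alcohol is made in two steps, and the two phenols are joined last by peroxidase/H2O2 cross-coupling, in which no ring forms.
- Stereochemistry: C8'' arises racemic in the radical combination. C7'' is set erythro to it when water adds to the quinone methide next to the 2,6-dimethoxyaryloxy group. The (7''R,8''S) enantiomer is then obtained by resolution on a chiral stationary phase.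

Key step: step 8

Remark: compounds 11 and 12 are racemates; where two stereocentres are present, the SMILES shows the relative configuration through the enantiomer that corresponds to 13.

**Route**

Step 1
Reactants: 1 2,4,6-trihydroxyacetophenone
Product: 2 1-[2,4-bis(benzyloxy)-6-hydroxyphenyl]ethan-1-one
Conditions: BnBr (2.1 equiv), K2CO3 (2.2 equiv), DMF, 0 °C to rt
Reagents that add atoms: benzyl bromide, BrCc1ccccc1
Why: Williamson etherification in which the two phenols not tied up in the hydrogen bond to the acetyl C=O react first, so that a limited amount of benzyl bromide should leave the chelated ortho OH free.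

Step 2
Reactants: 3 syringaldehyde (4-hydroxy-3,5-dimethoxybenzaldehyde)
Product: 4 4-(benzyloxy)-3,5-dimethoxybenzaldehyde
Conditions: BnBr (1.1 equiv), K2CO3 (1.2 equiv), DMF, 60 °C
Reagents that add atoms: benzyl bromide, BrCc1ccccc1
Why: Williamson etherification of the only phenol, which masks the phenoxide that would otherwise deactivate the aldehyde in the basic aldol step.

Step 3
Reactants: 2 1-[2,4-bis(benzyloxy)-6-hydroxyphenyl]ethan-1-one, 4 4-(benzyloxy)-3,5-dimethoxybenzaldehyde
Product: 5 (E)-1-[2,4-bis(benzyloxy)-6-hydroxyphenyl]-3-[4-(benzyloxy)-3,5-dimethoxyphenyl]prop-2-en-1-one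
Conditions: KOH (50% aq., excess), EtOH/THF, rt; then aq. HCl
Reagents that add atoms: none
Why: Claisen–Schmidt condensation of the methyl ketone enolate with a non-enolisable aldehyde, followed by E1cB dehydration to the conjugated (E)-enone, with benzyl ethers inert to the base.

Step 4
Reactants: 5 (E)-1-[2,4-bis(benzyloxy)-6-hydroxyphenyl]-3-[4-(benzyloxy)-3,5-dimethoxyphenyl]prop-2-en-1-one
Product: 6 5,7-bis(benzyloxy)-2-[4-(benzyloxy)-3,5-dimethoxyphenyl]-4H-chromen-4-one (tri-O-benzyltricin)
Conditions: I2 (10 mol%), DMSO, 130 °C
Reagents that add atoms: none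
Why: Iodine-catalysed oxidative cyclisation of a 2'-hydroxychalcone, in which the phenol ortho to the carbonyl adds to the enone (6-endo oxa-Michael closure of ring C) and α-iodination with loss of hydrogen iodide installs the C2=C3 bond while DMSO reoxidises the iodide.

Step 5
Reactants: 6 5,7-bis(benzyloxy)-2-[4-(benzyloxy)-3,5-dimethoxyphenyl]-4H-chromen-4-one
Product: 7 tricin (5,7-dihydroxy-2-(4-hydroxy-3,5-dimethoxyphenyl)-4H-chromen-4-one)
Conditions: H2 (1 atm), Pd/C (10 wt% palladium on carbon), THF/MeOH, rt
Reagents that add atoms: none
Why: Catalytic hydrogenolysis of three aryl benzyl ethers, under which the C2=C3 bond of the chromone (a vinylogous ester conjugated with ring B) and the methyl ethers should stay untouched at ambient pressure.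

Step 6
Reactants: 8 p-coumaric acid ((E)-3-(4-hydroxyphenyl)prop-2-enoic acid)
Product: 9 ethyl (E)-3-(4-hydroxyphenyl)prop-2-enoate
Conditions: EtOH, H2SO4 (cat.), reflux
Reagents that add atoms: ethanol, CCO
Why: Fischer esterification driven by the solvent excess, which needs no protection of the phenol and leaves the (E)-alkene unchanged.

Step 7
Reactants: 9 ethyl (E)-3-(4-hydroxyphenyl)prop-2-enoate
Product: 10 p-coumaryl alcohol (4-[(E)-3-hydroxyprop-1-en-1-yl]phenol)
Conditions: i-Bu2AlH (4 equiv), toluene, 0 °C; then EtOH, H2O
Reagents that add atoms: none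
Why: 1,2-Reduction of an α,β-unsaturated ester to the allylic alcohol by diisobutylaluminium hydride, where the excess covers the phenol proton and the aluminium phenoxide disfavours conjugate reduction, followed by a neutral work-up that spares the acid-sensitive product.

Step 8
Reactants: 7 tricin, 10 p-coumaryl alcohol
Product: 12 racemic erythro-(7''R*,8''S*)-4'',5,7-trihydroxy-3',5'-dimethoxy-4',8''-oxyflavonolignan-7'',9''-diol, via quinone methide 11 (not isolated)
Conditions: horseradish peroxidase, H2O2 (1 equiv), acetone/aq. NaOAc–AcOH buffer (pH 5), rt; 10 (1 equiv) and H2O2 fed slowly into 7 (3 equiv); then C18 chromatography to separate erythro from threo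
Reagents that add atoms: water, O
Why: H2O2 turns the heme of the peroxidase into its two-electron-oxidised form, which takes one electron each from the 4'-OH of 7 and the 4-OH of 10; the delocalised radical of 10 carries high spin density at C8'' and combines there with the O4'-centred radical of 7 to give quinone methide 11, to which water adds at C7'' with rearomatisation of the 4-hydroxyphenyl ring. This is the dehydrogenative β-O-4 cross-coupling of a monolignol with a phenol, known from lignification and from peroxidase/H2O2 couplings of monolignols with tricin and other phenols. No ring is closed; the two new bonds are O4'–C8'' and C7''–OH. C8'' forms in the radical combination without any chiral influence and is therefore racemic, while C7'' is set in the hydration, where the bulky 2,6-dimethoxyaryloxy group on C8'' should steer water to the face of the planar quinone methide that gives the erythro relation, a preference typical of β-ethers of 2,6-dimethoxyphenols and more pronounced in weakly acidic medium. Coupling through O4' alone is secured by 7 itself, since ring B has both positions ortho to the phenol blocked by methoxy groups and no conjugated side chain, and the 5- and 7-OH groups on the electron-poor ring A are not expected to be oxidised. Cross-coupling over homo-coupling of 10 is favoured by keeping 7 in excess (it cannot dimerise productively and is recovered) and by feeding 10 and H2O2 slowly, so that the stationary concentration of monolignol radical stays low.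

Step 9
Reactants: 12 racemic erythro-(7''R*,8''S*)-4'',5,7-trihydroxy-3',5'-dimethoxy-4',8''-oxyflavonolignan-7'',9''-diol
Product: 13 (-)-(7''R,8''S)-4'',5,7-trihydroxy-3',5'-dimethoxy-4',8''-oxyflavonolignan-7'',9''-diol
Conditions: preparative HPLC on an amylose tris(3,5-dimethylphenylcarbamate) chiral stationary phase, n-hexane/EtOH, rt; levorotatory fraction collected
Reagents that add atoms: none
Why: Resolution of a racemate by chromatography on a chiral stationary phase, where the enantiomers form transient diastereomeric adsorbates of different stability; no bond is made or broken, so the erythro relation from step 8 is kept, and the levorotatory fraction, whose 7''R,8''S configuration is to be confirmed by electronic circular dichroism, is the target.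

**Compound list**

1 | 2,4,6-trihydroxyacetophenone | CC(=O)c1c(O)cc(O)cc1O | starting material
2 | 1-[2,4-bis(benzyloxy)-6-hydroxyphenyl]ethan-1-one | CC(=O)c1c(O)cc(OCc2ccccc2)cc1OCc1ccccc1 | intermediate
3 | syringaldehyde (4-hydroxy-3,5-dimethoxybenzaldehyde) | COc1cc(C=O)cc(OC)c1O | starting material
4 | 4-(benzyloxy)-3,5-dimethoxybenzaldehyde | COc1cc(C=O)cc(OC)c1OCc1ccccc1 | intermediate
5 | (E)-1-[2,4-bis(benzyloxy)-6-hydroxyphenyl]-3-[4-(benzyloxy)-3,5-dimethoxyphenyl]prop-2-en-1-one | O=C(/C=C/c1cc(OC)c(OCc2ccccc2)c(OC)c1)c1c(O)cc(OCc2ccccc2)cc1OCc1ccccc1 | intermediate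
6 | 5,7-bis(benzyloxy)-2-[4-(benzyloxy)-3,5-dimethoxyphenyl]-4H-chromen-4-one | COc1cc(-c2cc(=O)c3c(OCc4ccccc4)cc(OCc4ccccc4)cc3o2)cc(OC)c1OCc1ccccc1 | intermediate
7 | tricin, 5,7-dihydroxy-2-(4-hydroxy-3,5-dimethoxyphenyl)-4H-chromen-4-one | COc1cc(-c2cc(=O)c3c(O)cc(O)cc3o2)cc(OC)c1O | intermediate
8 | p-coumaric acid, (E)-3-(4-hydroxyphenyl)prop-2-enoic acid | OC(=O)/C=C/c1ccc(O)cc1 | starting material
9 | ethyl (E)-3-(4-hydroxyphenyl)prop-2-enoate | CCOC(=O)/C=C/c1ccc(O)cc1 | intermediate
10 | p-coumaryl alcohol, 4-[(E)-3-hydroxyprop-1-en-1-yl]phenol | OC/C=C/c1ccc(O)cc1 | intermediate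
11 | quinone methide, 4-{3-hydroxy-2-[4-(5,7-dihydroxy-4-oxo-4H-chromen-2-yl)-2,6-dimethoxyphenoxy]propylidene}cyclohexa-2,5-dien-1-one, racemic at C8'', formed in the flask and not isolated | COc1cc(-c2cc(=O)c3c(O)cc(O)cc3o2)cc(OC)c1OC(CO)C=C1C=CC(=O)C=C1 | intermediate
12 | racemic erythro-(7''R*,8''S*)-4'',5,7-trihydroxy-3',5'-dimethoxy-4',8''-oxyflavonolignan-7'',9''-diol (SMILES shows the 7''R,8''S enantiomer of the racemate) | COc1cc(-c2cc(=O)c3c(O)cc(O)cc3o2)cc(OC)c1O[C@@H](CO)[C@H](O)c1ccc(O)cc1 | intermediate
13 | (-)-(7''R,8''S)-4'',5,7-trihydroxy-3',5'-dimethoxy-4',8''-oxyflavonolignan-7'',9''-diol | COc1cc(-c2cc(=O)c3c(O)cc(O)cc3o2)cc(OC)c1O[C@@H](CO)[C@H](O)c1ccc(O)cc1 | target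

**Step count and risks**

Total step count: 9. Longest linear sequence: 6 steps (steps 1, 3, 4, 5, 8, 9).

Steps most likely to fail:

1. Step 8. Combination of two monolignol radicals with each other (β–β, β–5 and β–O–4 homo-coupling) may outrun combination with the tricin radical. The phenolic product may re-enter the oxidation and be carried on to oligomers, and the hydration of the quinone methide may show too little erythro preference.

2. Step 9. Separation of the enantiomers on the chiral phase may be incomplete at preparative loading, because the polyphenol dissolves poorly in normal-phase eluents and the peaks tail. The fallback is an enzymatic kinetic resolution; it sets out from 12 and comes back at 13. Burkholderia cepacia lipase with vinyl acetate in THF/tert-butyl methyl ether at 30 °C should acylate only the primary 9''-OH and do so faster for one enantiomer; which one must be established on a small scale. If the levorotatory enantiomer reacts faster, its ester (7''R,8''S)-9''-O-acetyl-4'',5,7-trihydroxy-3',5'-dimethoxy-4',8''-oxyflavonolignan-7''-ol F1 is separated from unreacted alcohol on silica gel and methanolysed (K2CO3, MeOH, 0 °C) to 13. If the dextrorotatory enantiomer reacts faster, it is removed as (7''S,8''R)-9''-O-acetyl-4'',5,7-trihydroxy-3',5'-dimethoxy-4',8''-oxyflavonolignan-7''-ol F2 and the unreacted alcohol, taken to high conversion, is 13.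

3. Step 4. Hydrogen iodide formed in hot DMSO may cleave the benzyl ether next to the carbonyl or iodinate the electron-rich ring A, or the reaction may stall at the flavanone stage. The fallback closes ring C by acyl transfer and cyclodehydration instead of oxidation; it sets out from 2 and 4 and comes back at 6. Aldehyde 4 is oxidised under Pinnick conditions (NaClO2, NaH2PO4, 2-methyl-2-butene, t-BuOH/H2O) to 4-(benzyloxy)-3,5-dimethoxybenzoic acid F3. Steglich esterification of F3 with phenol 2 (EDC·HCl, DMAP, CH2Cl2) gives 2-acetyl-3,5-bis(benzyloxy)phenyl 4-(benzyloxy)-3,5-dimethoxybenzoate F4. Baker–Venkataraman rearrangement (KOH, pyridine, 50 °C) gives 1-[2,4-bis(benzyloxy)-6-hydroxyphenyl]-3-[4-(benzyloxy)-3,5-dimethoxyphenyl]propane-1,3-dione F5. Acid-catalysed cyclodehydration (H2SO4 cat., AcOH, 60 °C) closes ring C and gives 6.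

Further compounds
F1 | step 9 | (7''R,8''S)-9''-O-acetyl-4'',5,7-trihydroxy-3',5'-dimethoxy-4',8''-oxyflavonolignan-7''-ol | COc1cc(-c2cc(=O)c3c(O)cc(O)cc3o2)cc(OC)c1O[C@@H](COC(C)=O)[C@H](O)c1ccc(O)cc1
F2 | step 9 | (7''S,8''R)-9''-O-acetyl-4'',5,7-trihydroxy-3',5'-dimethoxy-4',8''-oxyflavonolignan-7''-ol | COc1cc(-c2cc(=O)c3c(O)cc(O)cc3o2)cc(OC)c1O[C@H](COC(C)=O)[C@@H](O)c1ccc(O)cc1
F3 | step 4 | 4-(benzyloxy)-3,5-dimethoxybenzoic acid | COc1cc(C(=O)O)cc(OC)c1OCc1ccccc1
F4 | step 4 | 2-acetyl-3,5-bis(benzyloxy)phenyl 4-(benzyloxy)-3,5-dimethoxybenzoate | CC(=O)c1c(OC(=O)c2cc(OC)c(OCc3ccccc3)c(OC)c2)cc(OCc2ccccc2)cc1OCc1ccccc1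
F5 | step 4 | 1-[2,4-bis(benzyloxy)-6-hydroxyphenyl]-3-[4-(benzyloxy)-3,5-dimethoxyphenyl]propane-1,3-dione | O=C(CC(=O)c1cc(OC)c(OCc2ccccc2)c(OC)c1)c1c(O)cc(OCc2ccccc2)cc1OCc1ccccc1
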